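**Plan**

1. Retrosynthesis first cuts the two aryl–prenyl C–C bonds at C3′/C5′ of ring B back to aryl bromides, then removes ring A by cutting C4a–C5 and C8–C8a.
2. The feature that permits this is that ring A carries its oxygens at C5 and C7 in the 1,3-pattern of an acetoacetate and shares only the C4a=C8a bond with ring C. C5–C8 can therefore be added as the bis-silyl dienol ether of methyl acetoacetate across C5=C6 of a monocyclic 5-bromo-4-pyranone, with bromide supplying the aromatic oxidation level.
3. Forward, ring C is made first: furan plus the aryl aldehyde, oxidative ring expansion to the 3-hydroxy-4-pyranone, O-methylation, C5 bromination.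
4. Ring A is then annulated, the benzyl group is exchanged for MOM, ring B is doubly prenylated and the MOM groups are removed.
5. The target is achiral; the only stereocentres on the way (carbinol, hemiacetal, cycloadduct) are racemic and are destroyed.

Key step: step 8

Remark: the target has no stereocentre and no stereogenic double bond, so "single enantiomer" is read as the one achiral structure drawn; 12 and 14 are used as the geometric mixtures in which they form, because that geometry is lost in step 8.

**Route**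

Step 1
Reactants: 1 3,5-dibromo-4-hydroxybenzaldehyde
Product: 2 4-(benzyloxy)-3,5-dibromobenzaldehyde
Conditions: BnBr (1.2 equiv), K2CO3, DMF, 60 °C
Reagents that add atoms: benzyl bromide, BrCc1ccccc1
Why: Williamson etherification of the acidic, hindered phenol; benzyl is chosen because, unlike an acetal, it should survive the hot aqueous acid of step 3 and the silyl triflate of step 8.

Step 2
Reactants: 2 4-(benzyloxy)-3,5-dibromobenzaldehyde, 3 furan
Product: 5 [4-(benzyloxy)-3,5-dibromophenyl](furan-2-yl)methanol (racemic), via 2-furyllithium 4 (not isolated)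
Conditions: 3 (1.3 equiv), n-BuLi (1.2 equiv), THF, −78 → 0 °C; then 2, −78 °C; H2O
Reagents that add atoms: none
Why: C2 lithiation of furan and 1,2-addition of the heteroaryllithium to the aldehyde, which at −78 °C should outrun bromine–lithium exchange (unfavourable for the stabilised 2-furyl anion); the carbinol centre forms racemic and is erased in step 3.

Step 3
Reactants: 5 [4-(benzyloxy)-3,5-dibromophenyl](furan-2-yl)methanol
Product: 8 2-[4-(benzyloxy)-3,5-dibromophenyl]-3-hydroxy-4H-pyran-4-one, via Achmatowicz hemiacetal 6 (not isolated), via chloro enone 7 (not isolated)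
Conditions: Cl2 (2.1 equiv), MeCN–H2O (3:1), −10 → 20 °C; then 85 °C
Reagents that add atoms: water, O
Why: Achmatowicz oxidative ring expansion, C4 chlorination of the resulting enone and acid hydrolysis with 1,3-oxygen transposition is the established one-pot conversion of secondary furfuryl alcohols into 2-substituted 3-hydroxy-4-pyranones (the maltol process); the benzyl ether and aryl bromides should be inert to cold chlorine and hot dilute HCl.

Step 4
Reactants: 8 2-[4-(benzyloxy)-3,5-dibromophenyl]-3-hydroxy-4H-pyran-4-one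
Product: 9 2-[4-(benzyloxy)-3,5-dibromophenyl]-3-methoxy-4H-pyran-4-one
Conditions: MeI (2 equiv), K2CO3, acetone, reflux
Reagents that add atoms: iodomethane, CI
Why: Williamson O-alkylation of the acidic enolic 3-OH, as in the methylation of maltol; it is the only acidic site.

Step 5
Reactants: 9 2-[4-(benzyloxy)-3,5-dibromophenyl]-3-methoxy-4H-pyran-4-one
Product: 10 2-[4-(benzyloxy)-3,5-dibromophenyl]-5-bromo-3-methoxy-4H-pyran-4-one
Conditions: Br2 (1.1 equiv), pyridine (2 equiv), CH2Cl2, 0 → 20 °C
Reagents that add atoms: bromine, BrBr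
Why: electrophilic α-bromination of the vinylogous ester by addition–elimination; C5 is the only nucleophilic ring carbon (α to C=O, β to O1), C6 is electrophilic, and the aryl ring is blocked and deactivated.

Step 6
Reactants: 11 methyl acetoacetate
Product: 12 methyl 3-(trimethylsilyloxy)but-2-enoate (E/Z mixture)
Conditions: TMSCl (1.5 equiv), Et3N (1.6 equiv), hexane, 20 °C
Reagents that add atoms: chlorotrimethylsilane, C[Si](C)(C)Cl
Why: silyl enol ether formation by soft enolisation of the β-keto ester.

Step 7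
Reactants: 12 methyl 3-(trimethylsilyloxy)but-2-enoate
Product: 14 1-methoxy-1,3-bis(trimethylsilyloxy)buta-1,3-diene, via lithium dienolate 13 (not isolated)
Conditions: LDA (1.1 equiv), THF, −78 °C; TMSCl (1.2 equiv), −78 → 20 °C
Reagents that add atoms: chlorotrimethylsilane, C[Si](C)(C)Cl
Why: γ-deprotonation of the silyloxy crotonate and O-silylation of the ester dienolate is the standard two-step preparation of this ketene-acetal diene.

Step 8
Reactants: 10 2-[4-(benzyloxy)-3,5-dibromophenyl]-5-bromo-3-methoxy-4H-pyran-4-one, 14 1-methoxy-1,3-bis(trimethylsilyloxy)buta-1,3-diene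
Product: 18 2-[4-(benzyloxy)-3,5-dibromophenyl]-5,7-dihydroxy-3-methoxy-4H-chromen-4-one, via silyloxypyrylium triflate 15 (not isolated), via bromo cycloadduct 16 (not isolated), via bis-silyl ether 17 (not isolated)
Conditions: TMSOTf (1.2 equiv), CH2Cl2, 0 °C; 14 (2 equiv), −78 → 20 °C; Et3N (4 equiv), 20 → 40 °C; 1 M HCl, THF, 20 °C
Reagents that add atoms: none
Why: Proposed new method: O-silylation of the C4 carbonyl gives pyrylium 15, whose unsubstituted, electrophilic C6 should take the CH2 terminus of 14 (vinylogous Mukaiyama–Michael), and the C4 silyl enol ether so formed should attack through its brominated C5 the O-silylated ester carbenium, so that C8–C8a and C4a–C5 form in one asynchronous formal [4+2] event to give 16. The closest known reaction types are the regioselective benzannulation of 2-bromoquinones with this diene, the silyl-triflate-mediated conjugate addition of 1,3-bis(silyloxy)dienes to chromones and the Michael–Claisen synthesis of resorcinols. Ring A closes as a six-membered carbocycle by 6-(enolexo)-exo-trig attack of C5 on the carboxonium carbon (a suprafacial, cis-fused closure if the event is concerted). The two ring-fusion centres of 16 are transient and need no control: ionisation of the mixed ketal should expel MeOSiMe3 to leave a ring-A bis(silyl) dienol ether, and Et3N should then remove the now allylic C8a–H with loss of bromide from C4a, an aromatisation-driven 1,2-elimination to 17, which mild acid desilylates to 18. The step needs regioselectivity (CH2 terminus to C6, ketene-acetal carbon to C5), secured by the polarity of the vinylogous ester and by the aryl and methoxy groups blocking C2, and it needs bromine to leave as HBr, which the silylated, non-basic medium should favour by suppressing retro-oxa-Michael opening of the pyranone; the bromide supplies the aromatic oxidation level, so no oxidant is needed.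

Step 9
Reactants: 18 2-[4-(benzyloxy)-3,5-dibromophenyl]-5,7-dihydroxy-3-methoxy-4H-chromen-4-one
Product: 19 2-(3,5-dibromo-4-hydroxyphenyl)-5,7-dihydroxy-3-methoxy-4H-chromen-4-one
Conditions: BCl3 (6 equiv), pentamethylbenzene (3 equiv), CH2Cl2, −78 → −20 °C; MeOH quench
Reagents that add atoms: none
Why: Lewis-acid debenzylation of an aryl benzyl ether with pentamethylbenzene as a non-basic benzyl-cation scavenger; at low temperature the 3-methoxy group, the aryl bromides and the pyranone should be untouched, and hydrogenolysis is avoided because of the C–Br bonds.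

Step 10
Reactants: 19 2-(3,5-dibromo-4-hydroxyphenyl)-5,7-dihydroxy-3-methoxy-4H-chromen-4-one
Product: 20 2-[3,5-dibromo-4-(methoxymethoxy)phenyl]-5-hydroxy-3-methoxy-7-(methoxymethoxy)-4H-chromen-4-one
Conditions: MOMCl (3 equiv), i-Pr2NEt (4 equiv), CH2Cl2, 0 → 20 °C
Reagents that add atoms: chloromethyl methyl ether, COCCl
Why: MOM ether formation at the two non-chelated phenols; the 5-OH is hydrogen-bonded to C4=O and should stay free under amine base, which is wanted because its phenoxide lowers the electrophilicity of the pyranone toward hydroxide in step 11.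

Step 11
Reactants: 20 2-[3,5-dibromo-4-(methoxymethoxy)phenyl]-5-hydroxy-3-methoxy-7-(methoxymethoxy)-4H-chromen-4-one, 21 prenylboronic acid pinacol ester
Product: 22 5-hydroxy-3-methoxy-7-(methoxymethoxy)-2-[4-(methoxymethoxy)-3,5-bis(3-methylbut-2-en-1-yl)phenyl]-4H-chromen-4-one
Conditions: 21 (3 equiv), Pd-PEPPSI-IPent (4 mol %), 5 M aq. KOH, THF, 70 °C
Reagents that add atoms: none
Why: twofold Suzuki–Miyaura coupling of the aryl dibromide with the 3,3-disubstituted allylboronate under a bulky NHC–palladium catalyst, a system known to favour the linear (α) prenyl arene because the allyl–palladium equilibrates to the primary σ-isomer before reductive elimination; MOM ethers are stable to the aqueous base.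

Step 12
Reactants: 22 5-hydroxy-3-methoxy-7-(methoxymethoxy)-2-[4-(methoxymethoxy)-3,5-bis(3-methylbut-2-en-1-yl)phenyl]-4H-chromen-4-one
Product: 23 5,7-dihydroxy-2-[4-hydroxy-3,5-bis(3-methylbut-2-en-1-yl)phenyl]-3-methoxy-4H-chromen-4-one
Conditions: 3 M aq. HCl–MeOH (1:5), 45 °C
Reagents that add atoms: none
Why: acid-catalysed acetal methanolysis of both MOM ethers under mild conditions of the kind routinely used on ortho-prenyl phenols without chroman formation.

**Compound list**

1 | 3,5-dibromo-4-hydroxybenzaldehyde | O=Cc1cc(Br)c(O)c(Br)c1 | starting material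
2 | 4-(benzyloxy)-3,5-dibromobenzaldehyde | O=Cc1cc(Br)c(OCc2ccccc2)c(Br)c1 | intermediate
3 | furan | c1ccoc1 | starting material
4 | 2-furyllithium | [Li]c1ccco1 | intermediate
5 | [4-(benzyloxy)-3,5-dibromophenyl](furan-2-yl)methanol (racemic) | OC(c1ccco1)c1cc(Br)c(OCc2ccccc2)c(Br)c1 | intermediate
6 | 2-[4-(benzyloxy)-3,5-dibromophenyl]-6-hydroxy-2H-pyran-3(6H)-one (racemic, anomeric mixture) | O=C1C=CC(O)OC1c1cc(Br)c(OCc2ccccc2)c(Br)c1 | intermediate
7 | 2-[4-(benzyloxy)-3,5-dibromophenyl]-4-chloro-6-hydroxy-2H-pyran-3(6H)-one (racemic, anomeric mixture) | O=C1C(Cl)=CC(O)OC1c1cc(Br)c(OCc2ccccc2)c(Br)c1 | intermediate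
8 | 2-[4-(benzyloxy)-3,5-dibromophenyl]-3-hydroxy-4H-pyran-4-one | O=c1ccoc(-c2cc(Br)c(OCc3ccccc3)c(Br)c2)c1O | intermediate
9 | 2-[4-(benzyloxy)-3,5-dibromophenyl]-3-methoxy-4H-pyran-4-one | COc1c(-c2cc(Br)c(OCc3ccccc3)c(Br)c2)occc1=O | intermediate
10 | 2-[4-(benzyloxy)-3,5-dibromophenyl]-5-bromo-3-methoxy-4H-pyran-4-one | COc1c(-c2cc(Br)c(OCc3ccccc3)c(Br)c2)occ(Br)c1=O | intermediate
11 | methyl acetoacetate | COC(=O)CC(C)=O | starting material
12 | methyl 3-(trimethylsilyloxy)but-2-enoate (E/Z mixture) | COC(=O)C=C(C)O[Si](C)(C)C | intermediate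
13 | lithium 1-methoxy-3-(trimethylsilyloxy)buta-1,3-dien-1-olate | [Li]OC(OC)=CC(=C)O[Si](C)(C)C | intermediate
14 | 1-methoxy-1,3-bis(trimethylsilyloxy)buta-1,3-diene (ketene-acetal geometry as formed) | COC(O[Si](C)(C)C)=CC(O[Si](C)(C)C)=C | intermediate
15 | 2-[4-(benzyloxy)-3,5-dibromophenyl]-5-bromo-3-methoxy-4-(trimethylsilyloxy)pyrylium trifluoromethanesulfonate | COc1c(-c2cc(Br)c(OCc3ccccc3)c(Br)c2)[o+]cc(Br)c1O[Si](C)(C)C.[O-]S(=O)(=O)C(F)(F)F | intermediate
16 | 2-[4-(benzyloxy)-3,5-dibromophenyl]-4a-bromo-3,5-dimethoxy-5,7-bis(trimethylsilyloxy)-4a,5,8,8a-tetrahydro-4H-chromen-4-one (racemic, cis ring fusion expected, C5 unassigned) | COC1=C(c2cc(Br)c(OCc3ccccc3)c(Br)c2)OC2CC(O[Si](C)(C)C)=CC(OC)(O[Si](C)(C)C)C2(Br)C1=O | intermediate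
17 | 2-[4-(benzyloxy)-3,5-dibromophenyl]-3-methoxy-5,7-bis(trimethylsilyloxy)-4H-chromen-4-one | COc1c(-c2cc(Br)c(OCc3ccccc3)c(Br)c2)oc2cc(O[Si](C)(C)C)cc(O[Si](C)(C)C)c2c1=O | intermediate
18 | 2-[4-(benzyloxy)-3,5-dibromophenyl]-5,7-dihydroxy-3-methoxy-4H-chromen-4-one | COc1c(-c2cc(Br)c(OCc3ccccc3)c(Br)c2)oc2cc(O)cc(O)c2c1=O | intermediate
19 | 2-(3,5-dibromo-4-hydroxyphenyl)-5,7-dihydroxy-3-methoxy-4H-chromen-4-one | COc1c(-c2cc(Br)c(O)c(Br)c2)oc2cc(O)cc(O)c2c1=O | intermediate
20 | 2-[3,5-dibromo-4-(methoxymethoxy)phenyl]-5-hydroxy-3-methoxy-7-(methoxymethoxy)-4H-chromen-4-one | COCOc1cc(O)c2c(c1)oc(-c1cc(Br)c(OCOC)c(Br)c1)c(OC)c2=O | intermediate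
21 | prenylboronic acid pinacol ester | CC(C)=CCB1OC(C)(C)C(C)(C)O1 | starting material
22 | 5-hydroxy-3-methoxy-7-(methoxymethoxy)-2-[4-(methoxymethoxy)-3,5-bis(3-methylbut-2-en-1-yl)phenyl]-4H-chromen-4-one | COCOc1cc(O)c2c(c1)oc(-c1cc(CC=C(C)C)c(OCOC)c(CC=C(C)C)c1)c(OC)c2=O | intermediate
23 | 5,7-dihydroxy-2-[4-hydroxy-3,5-bis(3-methylbut-2-en-1-yl)phenyl]-3-methoxy-4H-chromen-4-one (achiral) | COc1c(-c2cc(CC=C(C)C)c(O)c(CC=C(C)C)c2)oc2cc(O)cc(O)c2c1=O | target

**Count**

Total steps: 12. Longest linear sequence: 10 (steps 1–5 and 8–12); the diene branch is steps 6–7.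

**Steps most likely to fail**

Step 8. Ring closure may not follow the first C–C bond: the C5 silyl enol ether is hindered and deactivated by bromine, so desilylation of the carboxonium could win and leave an open-chain adduct. The diene may also be lost by protodesilylation. Once amine is present the pyranone may open by retro-oxa-Michael reaction and give up bromine as Br+ instead of HBr.
The fallback uses known chemistry, sets out from 2 and returns at 18; ring A is then bought as phloroglucinol and ring C is closed last. Pinnick oxidation of 2 should give 4-(benzyloxy)-3,5-dibromobenzoic acid F1, and oxalyl chloride with catalytic DMF its acid chloride, 4-(benzyloxy)-3,5-dibromobenzoyl chloride F2. Commercial 2-methoxy-1-(2,4,6-trihydroxyphenyl)ethanone is tri-O-aroylated with F2 in pyridine to give 2-(methoxyacetyl)benzene-1,3,5-triyl tris[4-(benzyloxy)-3,5-dibromobenzoate] F3. KOH in pyridine should induce the Baker–Venkataraman O→C aroyl shift to the 1,3-diketone, 3-hydroxy-5-{3-[4-(benzyloxy)-3,5-dibromophenyl]-2-methoxy-3-oxopropanoyl}-1,4-phenylene-type bis-aroate F4. NaOAc in AcOH at 100 °C cyclodehydrates it to the flavone 5,7-bis-aroate, 2-[4-(benzyloxy)-3,5-dibromophenyl]-3-methoxy-4-oxo-4H-chromene-5,7-diyl bis[4-(benzyloxy)-3,5-dibromobenzoate] F5. Saponification (K2CO3, MeOH–H2O) then gives 18.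

Step 11. Reductive elimination from the tertiary, γ-bound allyl–palladium would give 1,1-dimethylallyl isomers. The second coupling next to the MOM ether may stall or give protodebromination, and hot aqueous hydroxide may open the pyranone ring.
The fallback sets out from 20 and returns at 22. Stille coupling with allyltributylstannane (Pd(PPh3)4, toluene, 100 °C) has no regiochemical ambiguity and uses no hydroxide. It should give 2-[3,5-diallyl-4-(methoxymethoxy)phenyl]-5-hydroxy-3-methoxy-7-(methoxymethoxy)-4H-chromen-4-one F6. Cross-metathesis with excess 2-methyl-2-butene (second-generation ruthenium NHC benzylidene catalyst, CH2Cl2, 40 °C) then converts both allyl groups into prenyl groups and gives 22.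

Step 3. Acid may ionise the doubly activated carbinol before ring expansion. Over-chlorination, incomplete hydrolytic transposition of 7 and partial loss of the benzyl ether in the hot acid are further risks.
The fallback sets out from 2 and returns at 8; ring C is built by cycloaddition instead of from furan. A Lewis-acid hetero-Diels–Alder reaction of 2 with 1-methoxy-3-(trimethylsilyloxy)buta-1,3-diene (ZnCl2, THF; TFA work-up) should give racemic 2-[4-(benzyloxy)-3,5-dibromophenyl]-2,3-dihydro-4H-pyran-4-one F7. α′-Hydroxylation of its lithium enolate (LiHMDS, THF, −78 °C; 2-(phenylsulfonyl)-3-phenyloxaziridine) should give racemic 2-[4-(benzyloxy)-3,5-dibromophenyl]-3-hydroxy-2,3-dihydro-4H-pyran-4-one F8. Hypervalent-iodine oxidation (DMP, CH2Cl2) of the α-hydroxy ketone gives the 3,4-dione, which is 8 in its stable enol form.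

**Further compounds**

F1 | step 8 | 4-(benzyloxy)-3,5-dibromobenzoic acid | OC(=O)c1cc(Br)c(OCc2ccccc2)c(Br)c1
F2 | step 8 | 4-(benzyloxy)-3,5-dibromobenzoyl chloride | ClC(=O)c1cc(Br)c(OCc2ccccc2)c(Br)c1
F3 | step 8 | 2-(methoxyacetyl)benzene-1,3,5-triyl tris[4-(benzyloxy)-3,5-dibromobenzoate] | COCC(=O)c1c(OC(=O)c2cc(Br)c(OCc3ccccc3)c(Br)c2)cc(OC(=O)c2cc(Br)c(OCc3ccccc3)c(Br)c2)cc1OC(=O)c1cc(Br)c(OCc2ccccc2)c(Br)c1
F4 | step 8 | 1-[4-(benzyloxy)-3,5-dibromophenyl]-3-{2-hydroxy-4,6-bis[4-(benzyloxy)-3,5-dibromobenzoyloxy]phenyl}-2-methoxypropane-1,3-dione (racemic, enolisable) | COC(C(=O)c1cc(Br)c(OCc2ccccc2)c(Br)c1)C(=O)c1c(O)cc(OC(=O)c2cc(Br)c(OCc3ccccc3)c(Br)c2)cc1OC(=O)c1cc(Br)c(OCc2ccccc2)c(Br)c1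
F5 | step 8 | 2-[4-(benzyloxy)-3,5-dibromophenyl]-3-methoxy-4-oxo-4H-chromene-5,7-diyl bis[4-(benzyloxy)-3,5-dibromobenzoate] | COc1c(-c2cc(Br)c(OCc3ccccc3)c(Br)c2)oc2cc(OC(=O)c3cc(Br)c(OCc4ccccc4)c(Br)c3)cc(OC(=O)c3cc(Br)c(OCc4ccccc4)c(Br)c3)c2c1=O
F6 | step 11 | 2-[3,5-diallyl-4-(methoxymethoxy)phenyl]-5-hydroxy-3-methoxy-7-(methoxymethoxy)-4H-chromen-4-one | COCOc1cc(O)c2c(c1)oc(-c1cc(CC=C)c(OCOC)c(CC=C)c1)c(OC)c2=O
F7 | step 3 | 2-[4-(benzyloxy)-3,5-dibromophenyl]-2,3-dihydro-4H-pyran-4-one (racemic) | O=C1C=COC(c2cc(Br)c(OCc3ccccc3)c(Br)c2)C1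
F8 | step 3 | 2-[4-(benzyloxy)-3,5-dibromophenyl]-3-hydroxy-2,3-dihydro-4H-pyran-4-one (racemic, relative configuration unassigned) | O=C1C=COC(c2cc(Br)c(OCc3ccccc3)c(Br)c2)C1O
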